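**Retrosynthetic overview**

1. Locants (drimane): ring A = C1–C5 + C10 (C3–Br, C4 gem-dimethyl, C10–CH3); ring B = C5–C10 (C7=C8–C12H3, C9–C11H2–Ar). The target has C11 on the α-face (C9–H cis to the C10 methyl).
2. Last: aryl–CH2CO2H by Pd-catalysed α-arylation at an aryl bromide; C7=C8–CH3 from a C8 ketone through its kinetic C7 enol triflate and methyl cross-coupling.
3. Ring B is not cyclised: the cyclopentane C5–C6–C7–C8–C10 of a trans-hydrindane is enlarged to the cyclohexanone by a stereospecific semipinacol 1,2-shift of C10 from C8 to the exocyclic C9. This makes C9–C10 and sets the axial 9α-CH2Ar centre.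
4. Enabling feature: C8 ends sp2 (C7=C8) and sits between the quaternary C10 and the stereogenic C9, so it can be carried as a tertiary carbinol whose ring bond to C10 migrates. The C9 leaving-group centre comes from a Z-selective Wittig union with the arene arm and α-face osmylation.
5. Ring order: ring A + cyclopentane in one enantioselective bromonium-induced bicyclisation of a geranyl-derived dienyl propargylsilane (sets C3, C5, C10) → arene arm → ring B by ring enlargement.

Key step: step 12

Assumption: the antipode of the chiral Lewis base in step 3 is chosen by a test reaction so that bromine is delivered to the olefin face that leads to the (5S)-bromide 7; the (R)-descriptor written stands for that antipode.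

**Route**

Step 1
Reactants: 1 geranyl bromide; 2 1-(trimethylsilyl)propyne
Product: 4 (E)-(6,10-dimethylundeca-5,9-dien-1-yn-1-yl)trimethylsilane, via lithiated silylpropyne 3 (not isolated)
Conditions: 2, n-BuLi, THF, −78 → −20 °C; then 1, −78 °C → rt
Reagents that add atoms: none
Why: Propargylic lithiation of the silylpropyne and SN2 C-alkylation of the allylic bromide should extend the chain by the three alkyne carbons without touching the (E)-olefin; no stereocentre is formed.

Step 2
Reactants: 4
Product: 6 (E)-(7,11-dimethyldodeca-6,10-dien-2-yn-1-yl)trimethylsilane, via lithium acetylide 5 (not isolated)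
Conditions: MeLi·LiBr, THF, 0 °C → rt; then Me3SiCH2OTf, −78 °C → rt
Reagents that add atoms: (trimethylsilyl)methyl trifluoromethanesulfonate, C[Si](C)(C)COS(=O)(=O)C(F)(F)F
Why: MeLi·LiBr should cleave the alkynyl–silicon bond to the lithium acetylide, and acetylide alkylation with the silylmethyl triflate gives the propargylsilane terminator.

Step 3
Reactants: 6
Product: 7 (3aR,5S,7aS)-5-bromo-1-ethenylidene-4,4,7a-trimethyloctahydro-1H-indene
Conditions: DBDMH (1.05 equiv), O,O′-[(R)-3,3′-bis(2,4,6-triisopropylphenyl)-1,1′-binaphthalene-2,2′-diyl] N-triflylthiophosphoramide (10 mol %), toluene/CH2Cl2, −90 °C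
Reagents that add atoms: 1,3-dibromo-5,5-dimethylhydantoin (DBDMH), CC1(C)N(Br)C(=O)N(Br)C1=O
Why: Lewis-base-catalysed enantioselective bromonium-induced cation–olefin bicyclisation: the catalyst-bound Br+ selects one face of the terminal olefin (sets C3), the (E)-olefin closes ring A 6-endo through a chair with bromine equatorial and anti addition (sets C5 and C10 trans), and the tertiary C10 cation is trapped 5-exo by the propargylsilane with loss of Me3Si+ (SE2′) to give the exocyclic allene, as this terminator does in cationic polyene cyclisations that close trans-hydrindanes.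

Step 4
Reactants: 7
Product: 8 (3aR,5S,7aS)-5-bromo-4,4,7a-trimethyloctahydro-1H-inden-1-one
Conditions: O3, pyridine (3 equiv), CH2Cl2, −78 °C
Reagents that add atoms: ozone, [O-][O+]=O
Why: Ozonolysis should cleave the allene at the ring carbon to the cyclopentanone (central carbon lost as CO, terminus as formaldehyde); the C–Br bond and the three stereocentres are not involved.

Step 5
Reactants: 9 2,5-dibromohydroquinone
Product: 10 1,4-dibromo-2,5-bis(methoxymethoxy)benzene
Conditions: MOMCl, i-Pr2NEt, CH2Cl2, 0 °C → rt
Reagents that add atoms: chloromethyl methyl ether, COCCl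
Why: O-Alkylation of both phenols as MOM acetals gives a hydroquinone mask that tolerates organometallics and is removed at the end by dilute acid.

Step 6
Reactants: 10
Product: 12 2-[4-bromo-2,5-bis(methoxymethoxy)phenyl]ethanol, via aryllithium 11 (not isolated)
Conditions: n-BuLi (1.0 equiv), THF, −78 °C; then ethylene oxide, −78 °C → rt
Reagents that add atoms: ethylene oxide, C1CO1
Why: Single bromine–lithium exchange (the aryllithium is stabilised by the ortho MOM oxygen) and epoxide opening should install the two-carbon arm that becomes C11 and C9; the second bromine is kept for the acetic acid arm.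

Step 7
Reactants: 12
Product: 13 1-bromo-4-(2-bromoethyl)-2,5-bis(methoxymethoxy)benzene
Conditions: CBr4, PPh3, imidazole, CH2Cl2, 0 °C
Reagents that add atoms: carbon tetrabromide, BrC(Br)(Br)Br
Why: Appel bromination of the primary alcohol under buffered conditions that the MOM acetals tolerate.

Step 8
Reactants: 13
Product: 14 {2-[4-bromo-2,5-bis(methoxymethoxy)phenyl]ethyl}triphenylphosphonium bromide
Conditions: PPh3, MeCN, reflux
Reagents that add atoms: triphenylphosphine, c1ccc(cc1)P(c1ccccc1)c1ccccc1
Why: SN2 quaternisation of the primary alkyl bromide; the aryl bromide does not react with the phosphine.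

Step 9
Reactants: 8; 14
Product: 16 (1Z,3aR,5S,7aS)-5-bromo-1-{2-[4-bromo-2,5-bis(methoxymethoxy)phenyl]ethylidene}-4,4,7a-trimethyloctahydro-1H-indene, via phosphonium ylide 15 (not isolated)
Conditions: 14 (3 equiv), KN(SiMe3)2, THF, 0 °C; then 8, reflux
Reagents that add atoms: none
Why: Wittig olefination with a non-stabilised ylide; as in the ethylidenation of 17-oxo steroids, which have the same neopentyl cyclopentanone, the ylide substituent should end cis to the quaternary carbon (Z), and this geometry is what later defines C9.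

Step 10
Reactants: 16
Product: 17 (1R,3aR,5S,7aS)-5-bromo-1-{(1S)-2-[4-bromo-2,5-bis(methoxymethoxy)phenyl]-1-hydroxyethyl}-4,4,7a-trimethyloctahydro-1H-inden-1-ol
Conditions: OsO4 (5 mol %), NMO, acetone/H2O, rt
Reagents that add atoms: N-methylmorpholine N-oxide, C[N+]1([O-])CCOCC1; water, O
Why: Catalytic osmylation should add both oxygens syn from the α-face, opposite the angular methyl, which sets the α tertiary alcohol at C8 and the (S)-carbinol at C9 from the Z-olefin.

Step 11
Reactants: 17
Product: 18 (1R,3aR,5S,7aS)-5-bromo-1-{(1S)-2-[4-bromo-2,5-bis(methoxymethoxy)phenyl]-1-[(methylsulfonyl)oxy]ethyl}-4,4,7a-trimethyloctahydro-1H-inden-1-ol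
Conditions: MsCl, Et3N, CH2Cl2, −20 °C
Reagents that add atoms: methanesulfonyl chloride, CS(=O)(=O)Cl
Why: Only the secondary C9 hydroxyl is sulfonylated, since the tertiary C8 hydroxyl next to the quaternary carbon is too hindered; the C9 configuration is retained.

Step 12
Reactants: 18
Product: 20 (1S,4aR,6S,8aS)-6-bromo-1-{[4-bromo-2,5-bis(methoxymethoxy)phenyl]methyl}-5,5,8a-trimethyloctahydronaphthalen-2(1H)-one, via diethylaluminium alkoxide 19 (not isolated)
Conditions: Et3Al (3 equiv), CH2Cl2, −78 → 0 °C
Reagents that add atoms: none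
Why: Et3Al converts the tertiary C8–OH into a diethylaluminium alkoxide and, as a Lewis acid, loosens the C9–OMs bond; the alkoxide then pushes the C8–C10 bond onto C9 in a concerted 1,2-shift (semipinacol rearrangement) that expels mesylate and leaves the C8 carbonyl. The closest known reaction types are the organoaluminium-promoted pinacol-type rearrangement of β-mesyloxy alcohols and the D-homoannulation of 17-hydroxy-20-sulfonyloxy steroids, which have the same neopentyl cyclopentanol array. Ring B is not closed by a cyclisation: the cyclopentane C5–C6–C7–C8–C10 is enlarged by one atom when the exocyclic C9 is inserted between C8 and C10. The only new stereocentre, C9, is set by inversion at the carbon that carries the mesylate, so the configuration installed by the Z-olefin and the α-face osmylation is relayed into the axial 9α-CH2Ar group (C9–H cis to the C10 methyl), which equilibration of the ketone would not favour. The step needs migration of the quaternary C10 and not of the C7 methylene or closure to the 8,9-epoxide; this should be secured by the rotamer about C8–C9 that keeps the small C9–H under the angular methyl, which places C9–OMs antiperiplanar to C8–C10 and gauche to C8–C7 and C8–O, and by the higher migratory aptitude of the fully substituted carbon. C10 migrates with retention, so the trans ring fusion and C3 are untouched.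

Step 13
Reactants: 20
Product: 22 (1S,4aR,6S,8aS)-6-bromo-1-{[4-bromo-2,5-bis(methoxymethoxy)phenyl]methyl}-5,5,8a-trimethyl-1,4,4a,5,6,7,8,8a-octahydronaphthalen-2-yl trifluoromethanesulfonate, via potassium enolate 21 (not isolated)
Conditions: KN(SiMe3)2, THF, −78 °C; then PhNTf2, −78 → −20 °C
Reagents that add atoms: N-phenylbis(trifluoromethanesulfonimide), O=S(=O)(N(c1ccccc1)S(=O)(=O)C(F)(F)F)C(F)(F)F
Why: Kinetic deprotonation should remove an axial C7–H of the methylene (the C9–H is equatorial, hindered and poorly aligned with the carbonyl) and O-triflation fixes the C7=C8 position of the final olefin without touching C9; the equatorial C3–Br has no antiperiplanar hydrogen for elimination.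

Step 14
Reactants: 22
Product: 23 (1R,4aR,6S,8aR)-6-bromo-1-{[4-bromo-2,5-bis(methoxymethoxy)phenyl]methyl}-2,5,5,8a-tetramethyl-1,4,4a,5,6,7,8,8a-octahydronaphthalene
Conditions: MeMgBr, Fe(acac)3 (5 mol %), THF/NMP, −30 °C
Reagents that add atoms: methylmagnesium bromide, C[Mg]Br
Why: Iron-catalysed Kumada-type cross-coupling of the alkenyl triflate with MeMgBr installs C12 at C8; the aryl bromide and the neopentyl-type secondary alkyl bromide should not be activated under these conditions.

Step 15
Reactants: 23
Product: 24 methyl 2-(4-{[(1R,4aR,6S,8aR)-6-bromo-2,5,5,8a-tetramethyl-1,4,4a,5,6,7,8,8a-octahydronaphthalen-1-yl]methyl}-2,5-bis(methoxymethoxy)phenyl)acetate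
Conditions: BrZnCH2CO2Me, Pd(dba)2 (3 mol %), P(t-Bu)3 (3 mol %), THF, rt → 40 °C
Reagents that add atoms: bromozinc enolate of methyl acetate (Reformatsky reagent), COC(=O)C[Zn]Br
Why: Palladium-catalysed α-arylation of an ester (Negishi-type coupling of the Reformatsky reagent) at the aryl bromide; zerovalent palladium should not insert into the hindered secondary alkyl bromide, and the neutral zinc enolate leaves C9 and the olefin alone.

Step 16
Reactants: 24
Product: 26 peyssonoic acid A, via carboxylic acid 25 (not isolated)
Conditions: LiOH, THF/H2O, rt; then HCl (aq., 3 M), rt, argon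
Reagents that add atoms: lithium hydroxide, [Li+].[OH-]
Why: Saponification of the methyl ester followed in the same flask by aqueous acid hydrolysis of the two aryl MOM acetals; dilute aqueous acid at room temperature should not protonate the trisubstituted olefin, and the aqueous medium disfavours lactonisation of the 2-hydroxyphenylacetic acid.

**Compound list**

1 | geranyl bromide, (2E)-1-bromo-3,7-dimethylocta-2,6-diene | CC(C)=CCC/C(C)=C/CBr | starting material
2 | 1-(trimethylsilyl)propyne | CC#C[Si](C)(C)C | starting material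
3 | 3-lithio-1-(trimethylsilyl)propyne | [Li]CC#C[Si](C)(C)C | intermediate
4 | (E)-(6,10-dimethylundeca-5,9-dien-1-yn-1-yl)trimethylsilane | C[Si](C)(C)C#CCC/C=C(\C)CCC=C(C)C | intermediate
5 | lithium (E)-6,10-dimethylundeca-5,9-dien-1-yn-1-ide | [Li]C#CCC/C=C(\C)CCC=C(C)C | intermediate
6 | (E)-(7,11-dimethyldodeca-6,10-dien-2-yn-1-yl)trimethylsilane | C[Si](C)(C)CC#CCC/C=C(\C)CCC=C(C)C | intermediate
7 | (3aR,5S,7aS)-5-bromo-1-ethenylidene-4,4,7a-trimethyloctahydro-1H-indene (trans-fused, Br equatorial and cis to the angular methyl) | C=C=C1CC[C@H]2C(C)(C)[C@@H](Br)CC[C@]12C | intermediate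
8 | (3aR,5S,7aS)-5-bromo-4,4,7a-trimethyloctahydro-1H-inden-1-one | O=C1CC[C@H]2C(C)(C)[C@@H](Br)CC[C@]12C | intermediate
9 | 2,5-dibromohydroquinone | Oc1cc(Br)c(O)cc1Br | starting material
10 | 1,4-dibromo-2,5-bis(methoxymethoxy)benzene | COCOc1cc(Br)c(OCOC)cc1Br | intermediate
11 | [4-bromo-2,5-bis(methoxymethoxy)phenyl]lithium | [Li]c1cc(OCOC)c(Br)cc1OCOC | intermediate
12 | 2-[4-bromo-2,5-bis(methoxymethoxy)phenyl]ethanol | OCCc1cc(OCOC)c(Br)cc1OCOC | intermediate
13 | 1-bromo-4-(2-bromoethyl)-2,5-bis(methoxymethoxy)benzene | BrCCc1cc(OCOC)c(Br)cc1OCOC | intermediate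
14 | {2-[4-bromo-2,5-bis(methoxymethoxy)phenyl]ethyl}triphenylphosphonium bromide | [Br-].COCOc1cc(Br)c(OCOC)cc1CC[P+](c1ccccc1)(c1ccccc1)c1ccccc1 | intermediate
15 | {2-[4-bromo-2,5-bis(methoxymethoxy)phenyl]ethylidene}triphenylphosphorane | COCOc1cc(Br)c(OCOC)cc1CC=P(c1ccccc1)(c1ccccc1)c1ccccc1 | intermediate
16 | (1Z,3aR,5S,7aS)-5-bromo-1-{2-[4-bromo-2,5-bis(methoxymethoxy)phenyl]ethylidene}-4,4,7a-trimethyloctahydro-1H-indene (CH2Ar cis to the quaternary carbon) | COCOc1cc(Br)c(OCOC)cc1C/C=C2/CC[C@H]3C(C)(C)[C@@H](Br)CC[C@]23C | intermediate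
17 | (1R,3aR,5S,7aS)-5-bromo-1-{(1S)-2-[4-bromo-2,5-bis(methoxymethoxy)phenyl]-1-hydroxyethyl}-4,4,7a-trimethyloctahydro-1H-inden-1-ol (tertiary OH α) | COCOc1cc(Br)c(OCOC)cc1C[C@H](O)[C@@]2(O)CC[C@H]3C(C)(C)[C@@H](Br)CC[C@]23C | intermediate
18 | C9 mesylate of diol 17 | COCOc1cc(Br)c(OCOC)cc1C[C@H](OS(C)(=O)=O)[C@@]2(O)CC[C@H]3C(C)(C)[C@@H](Br)CC[C@]23C | intermediate
19 | diethylaluminium alkoxide of 18 | COCOc1cc(Br)c(OCOC)cc1C[C@H](OS(C)(=O)=O)[C@@]2(O[Al](CC)CC)CC[C@H]3C(C)(C)[C@@H](Br)CC[C@]23C | intermediate
20 | (1S,4aR,6S,8aS)-6-bromo-1-{[4-bromo-2,5-bis(methoxymethoxy)phenyl]methyl}-5,5,8a-trimethyloctahydronaphthalen-2(1H)-one (trans-decalin, CH2Ar axial and trans to the angular methyl) | O=C1CC[C@H]2C(C)(C)[C@@H](Br)CC[C@]2(C)[C@@H]1Cc1cc(OCOC)c(Br)cc1OCOC | intermediate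
21 | potassium C7=C8 enolate of 20 | [K+].[O-]C1=CC[C@H]2C(C)(C)[C@@H](Br)CC[C@]2(C)[C@@H]1Cc1cc(OCOC)c(Br)cc1OCOC | intermediate
22 | C7=C8 enol triflate of 20 | O=S(=O)(OC1=CC[C@H]2C(C)(C)[C@@H](Br)CC[C@]2(C)[C@@H]1Cc1cc(OCOC)c(Br)cc1OCOC)C(F)(F)F | intermediate
23 | (1R,4aR,6S,8aR)-6-bromo-1-{[4-bromo-2,5-bis(methoxymethoxy)phenyl]methyl}-2,5,5,8a-tetramethyl-1,4,4a,5,6,7,8,8a-octahydronaphthalene | CC1=CC[C@H]2C(C)(C)[C@@H](Br)CC[C@]2(C)[C@@H]1Cc1cc(OCOC)c(Br)cc1OCOC | intermediate
24 | methyl ester of bis-MOM peyssonoic acid A | CC1=CC[C@H]2C(C)(C)[C@@H](Br)CC[C@]2(C)[C@@H]1Cc1cc(OCOC)c(CC(=O)OC)cc1OCOC | intermediate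
25 | bis-MOM peyssonoic acid A | CC1=CC[C@H]2C(C)(C)[C@@H](Br)CC[C@]2(C)[C@@H]1Cc1cc(OCOC)c(CC(=O)O)cc1OCOC | intermediate
26 | peyssonoic acid A, 2-(4-{[(1R,4aR,6S,8aR)-6-bromo-2,5,5,8a-tetramethyl-1,4,4a,5,6,7,8,8a-octahydronaphthalen-1-yl]methyl}-2,5-dihydroxyphenyl)acetic acid | CC1=CC[C@H]2C(C)(C)[C@@H](Br)CC[C@]2(C)[C@@H]1Cc1cc(O)c(CC(=O)O)cc1O | target

**Step count and risks**

Total steps: 16. Longest linear sequence: 12 steps (steps 1–4 and 9–16 from geranyl bromide; equally steps 5–16 from 2,5-dibromohydroquinone).

Steps most likely to fail: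

1. Step 3 (enantioselective bromonium bicyclisation). Bromonium transfer between olefins may erode the facial bias; the C10 cation may lose a proton before the alkyne closes the five-membered ring; electrophilic bromine may consume the propargylsilane. Fallback (resolution in place of asymmetric catalysis): setting out from 6, racemic bicyclisation with Et2SBr·SbCl5Br in MeNO2 at −25 °C should give 7 together with the enantiomeric allene F1. Ozonolysis of the mixture as in step 4 gives 8 together with the enantiomeric ketone F2. The two ketones are separated by preparative chromatography on a chiral stationary phase, and the route is rejoined at 8.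

2. Step 12 (semipinacol ring enlargement). The C7 methylene may migrate in competition with C10; the alkoxide may close onto C9 to give the 8,9-epoxide; the electron-rich arene may participate at C11; the aluminium Lewis acid may cleave a MOM acetal. Fallback (halohydrin and silver in place of sulfonate and aluminium): setting out from olefin 16, NBS in aqueous DME should deliver bromine to C9 from the α-face with water opening at the tertiary C8, giving the bromohydrin F3. Ag2CO3/AgBF4 in CH2Cl2 then triggers the same 1,2-shift of C10 with inversion at C9 under non-basic conditions without an aluminium reagent. The route is rejoined at 20.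

3. Step 9 (Wittig olefination). Addition of the ylide to the neopentyl ketone may be slow and lose out to enolisation, and incomplete Z-selectivity would be carried into C9. Fallback (stepwise Horner–Wittig with separation of adducts): setting out from bromide 13 and ketone 8, Michaelis–Arbuzov reaction of 13 with Ph2POEt gives the phosphine oxide F4. Its lithio derivative (n-BuLi, THF, −78 °C) adds to 8 from the α-face, and the β-hydroxy phosphine oxide F5 is separated from its C9 epimer by chromatography. KH in DMF effects stereospecific syn-elimination to the Z-olefin, and the route is rejoined at 16.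

Further compounds
F1 | step 3 | (3aS,5R,7aR)-5-bromo-1-ethenylidene-4,4,7a-trimethyloctahydro-1H-indene (enantiomer of 7) | C=C=C1CC[C@@H]2C(C)(C)[C@H](Br)CC[C@@]12C
F2 | step 3 | (3aS,5R,7aR)-5-bromo-4,4,7a-trimethyloctahydro-1H-inden-1-one (enantiomer of 8) | O=C1CC[C@@H]2C(C)(C)[C@H](Br)CC[C@@]12C
F3 | step 12 | bromohydrin of 16 (C9–Br from the α-face, tertiary C8–OH β) | COCOc1cc(Br)c(OCOC)cc1C[C@H](Br)[C@]2(O)CC[C@H]3C(C)(C)[C@@H](Br)CC[C@]23C
F4 | step 9 | {2-[4-bromo-2,5-bis(methoxymethoxy)phenyl]ethyl}diphenylphosphine oxide | O=P(c1ccccc1)(c1ccccc1)CCc1cc(OCOC)c(Br)cc1OCOC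
F5 | step 9 | β-hydroxy phosphine oxide adduct of F4 and 8 (C8–OH β; C9 epimer that eliminates to the Z-olefin) | COCOc1cc(Br)c(OCOC)cc1C[C@@H](P(=O)(c1ccccc1)c1ccccc1)[C@]2(O)CC[C@H]3C(C)(C)[C@@H](Br)CC[C@]23C
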